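Take the leftover first: the fraction of the charged substrate still present after 50 h, with target reckoned as a share of the rest. Substrate is dosed into a stirred flask holding free catalyst, and the asked row varies the dosing time.

in all of them: free catalyst 0.05 mol%
- south-east: substrate 0.13 M (fed, over 1.2 h); run made earlier; the fed solution adds 0.10 times the starting volume
- south-west: substrate 0.30 M (fed, over 1.2 h); run made earlier; the fed solution adds 0.10 times the starting volume
- noon: substrate 0.20 M (fed, over 1.2 h); the fed solution adds 0.10 times the starting volume; time 50 h
- autumn: substrate 0.20 M (fed, over 2.5 h); the fed solution adds 0.10 times the starting volume; time 50 h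
- midnight: substrate 0.20 M (fed, over 5.0 h); the fed solution adds 0.10 times the starting volume; time 50 h
- summer: substrate 0.20 M (fed, over 10 h); the fed solution adds 0.10 times the starting volume; time 50 h
- dawn: substrate 0.20 M (fed, over 20 h); the fed solution adds 0.10 times the starting volume; time 50 h

| run | time / h | target / % | substrate / % |
|---|---|---|---|
| south-east | 2.50 | 9.9 | 89.6 |
| south-east | 8.00 | 28.1 | 65.6 |
| south-east | 15.0 | 41.6 | 43.0 |
| south-east | 20.0 | 48.0 | 30.3 |
| south-east | 30.0 | 57.1 | 18.5 |
| south-east | 40.0 | 63.6 | 9.0 |
| south-east | 48.0 | 66.1 | 5.1 |
| south-west | 8.00 | 43.7 | 40.1 |
| south-west | 15.0 | 59.4 | 15.2 |
| south-west | 20.0 | 65.9 | 7.2 |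
| south-west | 30.0 | 69.5 | 1.0 |
| south-west | 40.0 | 68.7 | 0 |
| south-west | 48.0 | 69.5 | 0.2 |

(scatter of a reading: 1 percentage point)

1. amount of target at the end, in percent of the substrate charged for noon, autumn, midnight, summer, dawn, in this order
2. how the row runs (rises, then falls / falls all the way / rises all the way / falls, then rises / hardly changes)

- charges are per starting volume, the dose included; the dosed solution carries all of it
- a reading or a percentage of target counts all its forms, free or not
- "hardly changes" means that all values lie within two and a half points (for a concentration: within two and a half percent of the largest)

Over its last readings the south-west run holds target flat with 0.2% substrate at the end, and target over substrate no longer present reads 69.5%; call this the plateau share. The south-east run reads 69.7% at 48.0 h, at another charge. End target is then the plateau share times one minus the leftover.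

Now turn the question round. For the row to leave the band of 2.50 points, either the share must shift with dosing time, or the share times the difference of the leftovers must exceed that band. The share did not follow the charge in these readings. The leftover can be reckoned: late substrate decay gives 0.0626 /h south-east and 0.143 /h south-west, a ratio of 2.28 against a charge ratio of 2.31. This pseudo-first-order constant, scaled to charge, reads 0.0958 /h for noon's charge. A steady feed multiplies the plain decay exp(−k·t) by (exp(k·tf) minus one)/(k·tf).

The reckoning here leaves 0.880% in noon, so target stands near 68.9%. In dawn, the first portion of the feed has 50 h in the flask and the last 30.0 h; the same constant leaves 0.830% of the first and 5.64% of the last. Their mean, 3.24%, lies above the mean over a steady feed, the decay curve being convex, and serves as the high side for dawn. Target then stands near 67.2%, a spread of 1.6 percentage points against the band of 2.50 points.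

The forecast gives 69.3%, 69.3%, 69.2%, 69%, 68.3%, shape hardly changes, on the ground that “Substrate appears in both the main and side rates, so its level cancels and dosing cannot change selectivity.” Its noon value stands 0.4 points above the reckoning here, with the same shape.

The flasks give 69.3%, 69.2%, 69.2%, 68.9%, 68.2%: hardly changes.

    target + free catalyst ⇌ isomer of the product + free catalyst, rate k1*[free catalyst]*[target] forward; the back reaction follows from the equilibrium constant (K = 0.423, k = 39.1 /M/min)
    catalyst intermediate → free catalyst + target (k = 22.0 /min)
    substrate → decomposition product (k = 6.59 × 10⁻⁶ /min)
    crystals ⇌ target, rate k4*(cs4 - [target]) while solid is left; crystals form when [target] > cs4 (solubility = 0.190 M, k = 0.953 /min)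
    substrate + free catalyst ⇌ catalyst intermediate (K = 2.13 /M, k = 27.7 /M/min)

With the simulated leftovers the plateau share gives 68.8% for noon against 69.3%, and 67.6% for dawn against 68.2%. In noon, substrate bound free catalyst as the catalyst intermediate, half of that step's turnover being done by 8.47 h, while target passed reversibly into the isomer of the product, the half-life of dissolved target by that forward step alone being 3.5 h at 8.47 h, shorter than 50 h. In dawn both steps ran during the feed, which ended at 20 h with substrate 45.5%, target 39.9% and isomer of the product 14.4%, and 2.77% of the substrate stood at 50 h.

The earlier runs and the new flask were computed with constants of no real substance; scatter was added.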